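A ratio starts the dispute. By 8.00 h, grey had made 4.44 times the Z (product) of blue, from 8.33 times the L (substrate). Both flasks stood under gas X held at 25 mM.

the same everywhere: X 25 mM (held)
- blue: L 0.12 M; run made earlier
- grey: L 1 M; run made earlier
- alder: L 0.20 M; time 15 h
- larch: L 0.50 M; time 15 h
- maple: L 1.2 M; time 15 h
- birch: L 0.74 M; time 15 h
- ash: L 0.25 M; time 15 h
- cedar: L 1.5 M; time 15 h

| run | time / h | Z / % | L / % |
|---|---|---|---|
| blue | 1.00 | 3 | 98 |
| blue | 2.00 | 13 | 87 |
| blue | 3.00 | 18 | 81 |
| blue | 4.00 | 19 | 77 |
| blue | 5.00 | 30 | 68 |
| blue | 6.00 | 37 | 66 |
| blue | 8.00 | 45 | 55 |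
| grey | 0.417 | 3 | 99 |
| grey | 1.00 | 0 | 97 |
| grey | 2.00 | 8 | 95 |
| grey | 3.00 | 11 | 91 |
| grey | 5.00 | 16 | 83 |
| grey | 6.00 | 18 | 83 |
| grey | 8.00 | 24 | 76 |

(each reading ± 2 percentage points)

* ranking by amount of Z, in percent of the L charged, from high to low, at 15 h (alder / larch / maple / birch / ash / cedar)
* the amount of Z, in percent of the L charged of the flask you put first, at 15 h
* the amount of Z, in percent of the L charged of the flask you put last, at 15 h

- at the start none of X is in solution

The first chemist holds to first order in L. Blue's L reading at 8.00 h gives a rate constant k of 0.0747 /h. So, on this view, Z stands at 67.4% by 15 h, whatever the charge.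

The second chemist points to grey. It read 24% Z against blue's 45%, a gap of 21 percentage points against a scatter of 2 points. The forecast is this chemist's: alder > ash > larch > birch > maple > cedar, with 66% first and 34% last. Its ground is that the rate data “indicates saturation in L at constant X”.

My own reckoning uses the same two runs. They give n = 0.704, the apparent order: the power of the L charged that the Z made by a fixed time follows. It is the logarithm of the Z ratio over the logarithm of the L ratio, and it carries the scatter of its readings. The percent of Z then goes as the charge to the power n minus one. So percent falls as the charge rises, and alder should stand 1.82 times above cedar. The forecast's two values differ from this, at a ratio of 1.94.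

The simulation gives alder > ash > larch > birch > maple > cedar, with 58.5% in alder and 29.3% in cedar. The forecast has the order, and alder stands 7.5 points below it. First order loses: its figure stands 38 points above cedar. Its region is a charge as low as blue's, where the gap is smaller: blue continued to 15 h gives 63.3%, 4.1 points below that figure.

    L + G ⇌ Z + E (K = 13.0, k = 9.99 × 10⁻⁴ /M/s)
    X ⇌ G, rate k2*(csat - [G]) (kL = 6.40 × 10⁻⁴ /s)

Here G is dissolved X and E is the by-product. The ratio of alder to cedar came to 2.00, against the 1.82 from n. In cedar at 15.0 h, the step L + G ⇌ Z + E has a relaxation half-life of 0.168 h, short against 15 h. In cedar at that time G stands at 0.0180 M, and it is made 1.05 times as fast as it is used up, each step taken net, close to a quasi-steady state.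

A neighbour of cedar holds 0.90 M of L. From cedar, n gives 34.0% Z. The computed value is 37.3%.

(The earlier runs and the new flask are simulated on assumed constants; the scatter is artificial.)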